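**Retrosynthetic overview**
- The target is the para C–O dimer of (S)-curcuphenol. The diaryl ether is cut oxidatively into two molecules of the free phenol: one ring is dearomatised to a quinol-ether dienone during the coupling, with no halide and no protecting group.
- (S)-Curcuphenol comes from (S)-2-(but-3-en-2-yl)-5-methylphenol by hydroboration and B-alkyl Suzuki coupling with 1-bromo-2-methylpropene.
- The benzylic stereocentre comes from an aromatic Claisen rearrangement (1,3-chirality transfer through an ortho-dienone) of the (R)-m-cresyl 1,3-dimethylallyl ether; ethenolysis then clips propenyl to vinyl.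
- The ether comes from Pd-catalysed asymmetric O-allylation of m-cresol through the symmetric 1,3-dimethylallyl–palladium intermediate.
- No ring is constructed: both benzene rings come intact from m-cresol.

Assumption: the (R,R)-DACH-phenyl Trost ligand is taken to give the (R)-ether in step 2; I could not fix this sense of induction from memory, so if the first run gives the (S)-ether the (S,S)-ligand is used and nothing else changes.

**Step 1**
Reactants: 1 rac-(E)-pent-3-en-2-ol
Product: 2 rac-(E)-methyl pent-3-en-2-yl carbonate
Conditions: ClCO2Me, pyridine, CH2Cl2, 0 °C to rt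
Reagents that add atoms: methyl chloroformate, COC(=O)Cl
Why: Simple O-acylation of a secondary allylic alcohol gives the carbonate leaving group needed for base-free palladium allylation; the racemic centre is irrelevant because it is erased in step 2.

**Step 2**
Reactants: 2 rac-(E)-methyl pent-3-en-2-yl carbonate; 3 m-cresol
Product: 4 (R,E)-1-methyl-3-(pent-3-en-2-yloxy)benzene
Conditions: Pd2(dba)3·CHCl3 (1 mol %), (R,R)-DACH-phenyl Trost ligand (3 mol %), CH2Cl2, rt
Reagents that add atoms: none
Why: Trost asymmetric allylic alkylation with a phenol nucleophile: both enantiomers of 2 ionise to the same symmetric syn,syn-1,3-dimethylallyl–palladium complex, and the chiral ligand directs the phenoxide (freed by the methoxide from the carbonate) to one of the two enantiotopic termini, which sets the (R)-C–O centre by desymmetrisation.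

**Step 3**
Reactants: 4 (R,E)-1-methyl-3-(pent-3-en-2-yloxy)benzene
Product: 6 (S,E)-5-methyl-2-(pent-3-en-2-yl)phenol, via ortho-dienone 5 (not isolated)
Conditions: Eu(fod)3 (10 mol %), CHCl3, 50 °C
Reagents that add atoms: none
Why: Lewis-acid-accelerated aromatic Claisen [3,3]-sigmatropic rearrangement: the chair transition state with the carbinol methyl pseudo-equatorial transfers the (R)-C–O centre suprafacially into the (S)-benzylic C–C centre with an E-propenyl group, bonding goes to the less hindered ortho carbon (para to the ring methyl), and dienone 5 re-aromatises by tautomerisation.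

**Step 4**
Reactants: 6 (S,E)-5-methyl-2-(pent-3-en-2-yl)phenol
Product: 7 (S)-2-(but-3-en-2-yl)-5-methylphenol
Conditions: second-generation Hoveyda–Grubbs catalyst RuCl2(H2IMes)(=CH-C6H4-2-OiPr) (3 mol %), ethylene (5 bar), 1,4-benzoquinone (10 mol %), CH2Cl2, 40 °C
Reagents that add atoms: ethylene, C=C
Why: Ethenolysis (cross-metathesis with excess ethylene) converts the 1,2-disubstituted propenyl group into a vinyl group; the free phenol is tolerated and benzoquinone suppresses ruthenium hydride isomerisation, so the allylic benzylic stereocentre is untouched.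

**Step 5**
Reactants: 7 (S)-2-(but-3-en-2-yl)-5-methylphenol; 8 1-bromo-2-methylprop-1-ene
Product: 10 (S)-curcuphenol [(S)-5-methyl-2-(6-methylhept-5-en-2-yl)phenol], via B-alkyl-9-BBN borane 9 (not isolated)
Conditions: 9-BBN (2.3 equiv), THF, 0 °C to rt; then 8 (1.5 equiv), Pd(dppf)Cl2·CH2Cl2 (3 mol %), 3 M aq NaOH, THF, 60 °C
Reagents that add atoms: 9-borabicyclo[3.3.1]nonane (9-BBN-H), B1C2CCCC1CCC2 (its atoms stay in intermediate 9 only)
Why: Anti-Markovnikov hydroboration of the terminal alkene (one further equivalent of borane is consumed by the phenol O–H) followed by B-alkyl Suzuki–Miyaura coupling with the alkenyl bromide builds the homoprenyl chain without touching the stereocentre.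

**Step 6**
Reactants: 10 (S)-curcuphenol (two molecules)
Product: 12 5-methyl-4-{5-methyl-2-[(2S)-6-methylhept-5-en-2-yl]phenoxy}-2-[(2S)-6-methylhept-5-en-2-yl]phenol (target), via quinol-ether dienone 11 (not isolated)
Conditions: CuCl2 (5 mol %), 1,4,7-triisopropyl-1,4,7-triazacyclononane (5 mol %), 2,6-diphenylpyridine (50 mol %), O2 (1 atm), toluene, 40 °C, stopped at about 40 % conversion, unreacted 10 recycled
Reagents that add atoms: none
Why: Proposed new method: a phenoxo complex of divalent copper held in the pocket of the bulky triazacyclononane ligand is oxidised by O2 to a copper-bound phenoxyl, whose para carbon (highest spin density and the only unhindered site) is attacked by the oxygen of a second copper phenoxide while C–C coupling is blocked by the ligand and the ortho sec-alkyl group, and the resulting 4-aryloxycyclohexa-2,5-dienone 11 (one ring dearomatised) tautomerises to the hydroquinone mono-aryl ether with both side-chain stereocentres untouched; the closest known reaction type is the copper/amine aerobic oxidative C–O coupling of 2,6- and 2,5-dialkylphenols that gives poly(phenylene oxide)s, here stopped at the dimer by low conversion.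

**Compound list**
1 | rac-(E)-pent-3-en-2-ol | C/C=C/C(C)O | starting material
2 | rac-(E)-methyl pent-3-en-2-yl carbonate | C/C=C/C(C)OC(=O)OC | intermediate
3 | m-cresol (3-methylphenol) | Cc1cccc(O)c1 | starting material
4 | (R,E)-1-methyl-3-(pent-3-en-2-yloxy)benzene | Cc1cccc(O[C@H](C)/C=C/C)c1 | intermediate
5 | 3-methyl-6-[(2S,3E)-pent-3-en-2-yl]cyclohexa-2,4-dien-1-one (ring C6 epimers) | O=C1C=C(C)C=CC1[C@@H](C)/C=C/C | intermediate (not isolated)
6 | (S,E)-5-methyl-2-(pent-3-en-2-yl)phenol | Cc1ccc([C@@H](C)/C=C/C)c(O)c1 | intermediate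
7 | (S)-2-(but-3-en-2-yl)-5-methylphenol | Cc1ccc([C@@H](C)C=C)c(O)c1 | intermediate
8 | 1-bromo-2-methylprop-1-ene | CC(C)=CBr | starting material
9 | 9-[(3S)-3-{2-[(9-borabicyclo[3.3.1]nonan-9-yl)oxy]-4-methylphenyl}butyl]-9-borabicyclo[3.3.1]nonane | Cc1ccc([C@@H](C)CCB2C3CCCC2CCC3)c(OB2C3CCCC2CCC3)c1 | intermediate (not isolated)
10 | (S)-curcuphenol, (S)-5-methyl-2-(6-methylhept-5-en-2-yl)phenol | Cc1ccc([C@@H](C)CCC=C(C)C)c(O)c1 | intermediate
11 | 5-methyl-2-[(2S)-6-methylhept-5-en-2-yl]-4-{5-methyl-2-[(2S)-6-methylhept-5-en-2-yl]phenoxy}cyclohexa-2,5-dien-1-one (C4 epimers) | O=C1C([C@@H](C)CCC=C(C)C)=CC(Oc2cc(C)ccc2[C@@H](C)CCC=C(C)C)C(C)=C1 | intermediate (not isolated)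
12 | 5-methyl-4-{5-methyl-2-[(2S)-6-methylhept-5-en-2-yl]phenoxy}-2-[(2S)-6-methylhept-5-en-2-yl]phenol | CC(C)=CCC[C@H](C)c1cc(Oc2cc(C)ccc2[C@@H](C)CCC=C(C)C)c(C)cc1O | target

**Step count**
Total: 6 steps. Longest linear sequence: 6 steps (1 to 12); 5 steps from m-cresol.

**Three steps most likely to fail, with fallbacks**

Step 6 (oxidative C–O dimerisation). The risks are C–C coupled dimers, chain growth past the dimer, and a yield near 25–30 % per pass. A one-electron copper system is chosen because a two-electron oxidant would give a phenoxonium ion that the side-chain alkene can capture. The fallback leaves oxidative coupling for a halide-based Ullmann ether synthesis and sets out from 10: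
- Para-bromination of 10 (NBS, MeCN, −30 °C) gives (S)-4-bromo-5-methyl-2-(6-methylhept-5-en-2-yl)phenol F1.
- O-allylation (allyl bromide, K2CO3, acetone) gives its allyl ether, (S)-1-(allyloxy)-4-bromo-5-methyl-2-(6-methylhept-5-en-2-yl)benzene F2.
- Ullmann coupling of F2 with a second equivalent of 10 (CuI, picolinic acid, K3PO4, DMSO, 90 °C) gives the O-allyl ether of the target F3.
- Deallylation (Pd(PPh3)4, morpholine, THF, rt) returns to the route at 12.

Step 3 (Claisen rearrangement). The risks are attack at the ortho carbon between OH and CH3, and loss of chirality transfer through ionisation or a boat pathway. The fallback drops the sigmatropic route for an intermolecular catalytic asymmetric C–C bond formation with the ring position fixed beforehand; it sets out from 3: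
- Ortho-formylation of 3 (MgCl2, Et3N, paraformaldehyde, MeCN, reflux) gives 2-hydroxy-4-methylbenzaldehyde F4.
- Wittig methylenation (Ph3P=CH2, 2.2 equiv, THF) gives 5-methyl-2-vinylphenol F5.
- Silylation (TBSCl, imidazole, DMF) gives tert-butyldimethyl(5-methyl-2-vinylphenoxy)silane F6.
- Nickel-catalysed asymmetric hydrovinylation ([(η3-C3H5)NiBr]2, binaphthol-derived phosphoramidite of the enantiomer that gives the S product, Na[B(3,5-(CF3)2C6H3)4], ethylene 1 atm, CH2Cl2, −70 °C) gives (S)-[2-(but-3-en-2-yl)-5-methylphenoxy](tert-butyl)dimethylsilane F7.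
- Desilylation (Bu4NF, THF) returns to the route at 7.

Step 2 (asymmetric O-allylation). The risk is that the acyclic 1,3-dimethylallyl system gives only moderate ee, and that reversible ionisation of the aryl ether erodes it further. Any minor enantiomer becomes a hard-to-separate heterochiral diastereomer of 12 in step 6. The fallback replaces catalytic desymmetrisation by kinetic resolution plus stereospecific substitution and sets out from 1:
- Sharpless kinetic resolution of 1 (D-(−)-diisopropyl tartrate, Ti(OiPr)4, tBuOOH 0.6 equiv, 4 Å sieves, CH2Cl2, −20 °C) leaves (S,E)-pent-3-en-2-ol F8 in high ee.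
- Mitsunobu etherification of F8 with 3 (PPh3, DIAD, THF, 0 °C; SN2 with inversion) returns to the route at 4.

**Further compounds**
F1 | step 6 | (S)-4-bromo-5-methyl-2-(6-methylhept-5-en-2-yl)phenol | Cc1cc(O)c([C@@H](C)CCC=C(C)C)cc1Br
F2 | step 6 | (S)-1-(allyloxy)-4-bromo-5-methyl-2-(6-methylhept-5-en-2-yl)benzene | Cc1cc(OCC=C)c([C@@H](C)CCC=C(C)C)cc1Br
F3 | step 6 | 1-(allyloxy)-5-methyl-4-{5-methyl-2-[(2S)-6-methylhept-5-en-2-yl]phenoxy}-2-[(2S)-6-methylhept-5-en-2-yl]benzene | Cc1cc(OCC=C)c([C@@H](C)CCC=C(C)C)cc1Oc2cc(C)ccc2[C@@H](C)CCC=C(C)C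
F4 | step 3 | 2-hydroxy-4-methylbenzaldehyde | Cc1ccc(C=O)c(O)c1
F5 | step 3 | 5-methyl-2-vinylphenol | Cc1ccc(C=C)c(O)c1
F6 | step 3 | tert-butyldimethyl(5-methyl-2-vinylphenoxy)silane | Cc1ccc(C=C)c(O[Si](C)(C)C(C)(C)C)c1
F7 | step 3 | (S)-[2-(but-3-en-2-yl)-5-methylphenoxy](tert-butyl)dimethylsilane | Cc1ccc([C@@H](C)C=C)c(O[Si](C)(C)C(C)(C)C)c1
F8 | step 2 | (S,E)-pent-3-en-2-ol | C/C=C/[C@H](C)O
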